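**Plan**

- Cuts: (a) the bond from the bridging CH2 to ring B (the 2-acyl-4,4-dimethylcyclohexane-1,3,5-trione ring), giving an aldehyde on ring A (the arene) and acetylfilicinic acid; (b) in ring B, the bond between the ring CH carbon and the oxygen-bearing carbon next to CMe2; (c) on ring A, the C–acetyl, O–methyl and C–formyl bonds.
- Enabling feature: ring B consists of one C(=O)–CMe2–C(=O) unit and one triacyl carbon carrying two acetyl groups. The acyl carbon next to CMe2 and an acetyl methyl carbon lie 1,5 across that triacyl carbon, so ring B is the C-acyl isomer of an enol δ-lactone (a 2H-pyran-2,4-dione) in which the same acyl carbon sits on the enol oxygen. CMe2 has no α-hydrogen and the two acetyl groups are equivalent, so only one closure is possible.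
- Forward: the lactone is made from acetylacetone and dimethylmalonyl dichloride and is then rearranged to ring B by O-to-C acyl transposition. Ring A is elaborated from 2,4,6-trihydroxytoluene by formylation, para-selective O-methylation and acetylation at the last free position. Rings A and B are joined last by reductive Knoevenagel alkylation, which makes the unsymmetrical CH2 bridge without free formaldehyde.
- Stereochemistry: the target has no stereocentre, so there is nothing to control.

Key step: step 2

Remark: all β-polycarbonyl compounds are written as one enol tautomer; tautomers are not distinguished.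

**Step 1**
Reactants: 1 acetylacetone (pentane-2,4-dione); 2 dimethylmalonyl dichloride (2,2-dimethylpropanedioyl dichloride)
Product: 4 5-acetyl-3,3,6-trimethyl-2H-pyran-2,4(3H)-dione (enol δ-lactone), via triacylmethane acid chloride 3 (not isolated)
Conditions: MgCl2 (1.1 equiv), pyridine (2.2 equiv), CH2Cl2, 0 °C → rt, slow addition of 2; cold dilute HCl wash; crude 4 used soon
Reagents that add atoms: none
Why: Magnesium-enolate C-acylation (Rathke-type soft enolisation) of the 1,3-diketone at its central carbon by one acid chloride of 2 should give 3, whose enol oxygen then closes the six-membered enol lactone on the second acid chloride; 2 has no α-hydrogen, so no ketene path exists, and the two acetyl groups are equivalent, so only one lactone can form.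

**Step 2**
Reactants: 4 5-acetyl-3,3,6-trimethyl-2H-pyran-2,4(3H)-dione
Product: 6 acetylfilicinic acid (2-acetyl-3,5-dihydroxy-4,4-dimethylcyclohexa-2,5-dien-1-one), via open-chain keto ester 5 (not isolated)
Conditions: NaOMe (1.05 equiv), MeOH–THF, 0 °C; evaporate; LiN(iPr)2 (2.5 equiv), THF, −78 °C → rt; then 1 M HCl
Reagents that add atoms: none
Why: Methoxide should add to the lactone carbonyl of 4 (an enol ester) and open the ring to the sodium enolate of keto ester 5, in which the former lactone carbon is a methyl ester on the CMe2 carbon and the two acetyl groups on the triacyl carbon are equivalent. LiN(iPr)2 then removes a proton from one acetyl methyl group, and the terminal carbon of this dianion attacks the ester carbonyl (Dieckmann condensation, 6-(enolexo)-exo-trig), so that the bond between the future bridge-bearing ring CH and the C–O carbon next to CMe2 is made and methoxide leaves. The closest known reaction types are the alkoxide-induced rearrangement of enol lactones to cyclic 1,3-diones (benzylidenephthalide to 2-phenylindane-1,3-dione), the methoxide opening of 2-pyranones to polyketo esters and the Claisen cyclisation of polyketide dianions to acylphloroglucinols. No stereocentre is formed. The step needs regioselectivity in the ring opening and in the attacking carbon: the acyl carbon is the hard electrophilic site for methoxide, CMe2 has no α-hydrogen, both acetyl groups give the same ring, and any other closure would be four-membered. The final deprotonation of 6 to its vinylogous carboxylate should make the sequence irreversible.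

**Step 3**
Reactants: 7 2,4,6-trihydroxytoluene (2-methylbenzene-1,3,5-triol)
Product: 9 2,4,6-trihydroxy-3-methylbenzaldehyde, via aryl iminium chloride 8 (not isolated)
Conditions: POCl3 (1.1 equiv), DMF (1.5 equiv), EtOAc, 0 °C → rt; then H2O, 60 °C
Reagents that add atoms: N,N-dimethylformamide, CN(C)C=O; water, O
Why: Vilsmeier–Haack formylation of the electron-rich triol should give the iminium salt 8 and, after hydrolysis, aldehyde 9; the two free ring positions of 7 are equivalent by symmetry, so only one monoaldehyde can form, and the first formyl group slows a second substitution.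

**Step 4**
Reactants: 9 2,4,6-trihydroxy-3-methylbenzaldehyde
Product: 10 2,6-dihydroxy-4-methoxy-3-methylbenzaldehyde
Conditions: Me2SO4 (1.0 equiv), K2CO3 (1.0 equiv), acetone, rt
Reagents that add atoms: dimethyl sulfate, COS(=O)(=O)OC
Why: In this Williamson etherification the 4-hydroxyl (para to the formyl group) is the most acidic one and the only one not held in a hydrogen bond to the formyl oxygen, so one equivalent of base and of methylating agent should methylate it selectively, which places the methoxy group between the methyl group and the last free ring position.

**Step 5**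
Reactants: 10 2,6-dihydroxy-4-methoxy-3-methylbenzaldehyde
Product: 12 3-acetyl-2,6-dihydroxy-4-methoxy-5-methylbenzaldehyde, via difluoroboron chelate 11 (not isolated)
Conditions: AcOH (excess), BF3·OEt2 (3 equiv), 80 °C; then H2O–MeOH, 60 °C
Reagents that add atoms: acetic acid, CC(=O)O
Why: Friedel–Crafts acylation by the acetic acid–BF3 complex should occur at the single free ring position, which is ortho or para to all three oxygen donors and meta to the formyl group (the same reaction type as the second acetylation of 2,4,6-trihydroxyacetophenone to 2,4-diacetylphloroglucinol); the product is held as the boron chelate 11 until aqueous work-up.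

**Step 6**
Reactants: 6 acetylfilicinic acid; 12 3-acetyl-2,6-dihydroxy-4-methoxy-5-methylbenzaldehyde
Product: 14 target CNP0313340.0 (2-acetyl-6-[(3-acetyl-2,6-dihydroxy-4-methoxy-5-methylphenyl)methyl]-3,5-dihydroxy-4,4-dimethylcyclohexa-2,5-dien-1-one), via arylidene trione 13 (not isolated)
Conditions: Hantzsch ester (diethyl 2,6-dimethyl-1,4-dihydropyridine-3,5-dicarboxylate, 1.1 equiv), L-proline (20 mol %), CH2Cl2–EtOH, rt → 40 °C
Reagents that add atoms: none
Why: In this organocatalytic reductive Knoevenagel alkylation the only C–H acidic ring carbon of 6 should condense with the aldehyde of 12 (the chelated aryl ketone is far less electrophilic) to the arylidene trione 13, an o-quinone-methide-like acceptor that takes up hydride from the Hantzsch ester at the benzylic carbon, so the CH2 bridge is formed between two different partners and no symmetrical dimer can arise.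

**Compound list**

1 | acetylacetone (pentane-2,4-dione) | CC(=O)CC(C)=O | starting material
2 | dimethylmalonyl dichloride | CC(C)(C(Cl)=O)C(Cl)=O | starting material
3 | 4-acetyl-2,2-dimethyl-3,5-dioxohexanoyl chloride (present as magnesium enolate) | CC(=O)C(C(C)=O)C(=O)C(C)(C)C(Cl)=O | intermediate (not isolated)
4 | 5-acetyl-3,3,6-trimethyl-2H-pyran-2,4(3H)-dione | CC(=O)C1=C(C)OC(=O)C(C)(C)C1=O | intermediate
5 | methyl 4-acetyl-2,2-dimethyl-3,5-dioxohexanoate (present as sodium enolate) | COC(=O)C(C)(C)C(=O)C(C(C)=O)C(C)=O | intermediate (not isolated)
6 | acetylfilicinic acid (2-acetyl-3,5-dihydroxy-4,4-dimethylcyclohexa-2,5-dien-1-one) | CC(=O)C1=C(O)C(C)(C)C(O)=CC1=O | intermediate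
7 | 2,4,6-trihydroxytoluene | Cc1c(O)cc(O)cc1O | starting material
8 | N,N-dimethyl-(2,4,6-trihydroxy-3-methylphenyl)methaniminium chloride | C[N+](C)=Cc1c(O)c(C)c(O)cc1O.[Cl-] | intermediate (not isolated)
9 | 2,4,6-trihydroxy-3-methylbenzaldehyde | O=Cc1c(O)c(C)c(O)cc1O | intermediate
10 | 2,6-dihydroxy-4-methoxy-3-methylbenzaldehyde | COc1cc(O)c(C=O)c(O)c1C | intermediate
11 | difluoroboron chelate of 12 (boron bridging the acetyl oxygen and the adjacent phenol oxygen) | CC1=[O+][B-](F)(F)Oc2c(C=O)c(O)c(C)c(OC)c12 | intermediate (not isolated)
12 | 3-acetyl-2,6-dihydroxy-4-methoxy-5-methylbenzaldehyde | COc1c(C)c(O)c(C=O)c(O)c1C(C)=O | intermediate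
13 | 2-acetyl-6-[(3-acetyl-2,6-dihydroxy-4-methoxy-5-methylphenyl)methylidene]-3-hydroxy-4,4-dimethylcyclohex-2-ene-1,5-dione (alkene geometry not defined) | COc1c(C)c(O)c(C=C2C(=O)C(C)(C)C(O)=C(C(C)=O)C2=O)c(O)c1C(C)=O | intermediate (not isolated)
14 | CNP0313340.0, 2-acetyl-6-[(3-acetyl-2,6-dihydroxy-4-methoxy-5-methylphenyl)methyl]-3,5-dihydroxy-4,4-dimethylcyclohexa-2,5-dien-1-one | COc1c(C)c(O)c(CC2=C(O)C(C)(C)C(O)=C(C(C)=O)C2=O)c(O)c1C(C)=O | target

Total step count: 6. Longest linear sequence: 4 steps (7 → 9 → 10 → 12 → 14); the ring-B branch (1 + 2 → 4 → 6) has 2 steps before the union.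

**Steps most likely to fail**

Step 2. Methoxide may add to the methyl-bearing ring carbon of the lactone (conjugate opening that leaves a carboxylate) instead of to the lactone carbonyl, or an acetyl group may be lost by retro-Claisen cleavage before the second deprotonation. The fallback does not pass through the lactone. It sets out from 2, which with one equivalent of methanol (CH2Cl2, −20 °C, distillation) should give methyl 3-chloro-2,2-dimethyl-3-oxopropanoate F1. This acylates the magnesium enolate of 1 (MgCl2, pyridine) at carbon to give keto ester 5 as an isolated, purified compound. LiN(iPr)2 (3 equiv, THF, −78 °C → rt) then closes 5 by Dieckmann condensation, and the route is rejoined at 6.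

Step 6. Condensation of the doubly chelated, electron-rich aldehyde may be slow, and the arylidene intermediate may be captured by a second molecule of 6 or by the neighbouring phenol (cyclodehydration to a xanthene-type ring) before hydride transfer. The fallback sets out from 12. Reductive amination (Me2NH·HCl, NaBH(OAc)3, 1,2-dichloroethane) should give the Mannich base 1-[3-[(dimethylamino)methyl]-2,4-dihydroxy-6-methoxy-5-methylphenyl]ethanone F2. Heating F2 with 6 in dioxane at 90 °C should expel dimethylamine and generate the o-quinone methide, which is captured by the ring CH of 6 (Michael addition), and the route is rejoined at 14.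

Step 5. The Lewis acid may promote condensation of the free aldehyde with the nucleophilic ring position of a second molecule, stop at O-acetylation, or cleave the methyl ether on long heating. The fallback sets out from 10. Bromination at the only free position (N-bromosuccinimide, MeCN, 0 °C) should give 3-bromo-2,6-dihydroxy-4-methoxy-5-methylbenzaldehyde F3. Stille coupling with tributyl(1-ethoxyvinyl)stannane (Pd(PPh3)4, dioxane, 100 °C) gives 3-(1-ethoxyethenyl)-2,6-dihydroxy-4-methoxy-5-methylbenzaldehyde F4. Hydrolysis of the enol ether (1 M HCl, THF, rt) rejoins the route at 12.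

**Further compounds**

F1 | step 2 | methyl 3-chloro-2,2-dimethyl-3-oxopropanoate | COC(=O)C(C)(C)C(Cl)=O
F2 | step 6 | 1-[3-[(dimethylamino)methyl]-2,4-dihydroxy-6-methoxy-5-methylphenyl]ethanone | COc1c(C)c(O)c(CN(C)C)c(O)c1C(C)=O
F3 | step 5 | 3-bromo-2,6-dihydroxy-4-methoxy-5-methylbenzaldehyde | COc1c(C)c(O)c(C=O)c(O)c1Br
F4 | step 5 | 3-(1-ethoxyethenyl)-2,6-dihydroxy-4-methoxy-5-methylbenzaldehyde | CCOC(=C)c1c(O)c(C=O)c(O)c(C)c1OC
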